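**Plan**

- Retrosynthesis: remove the C15 acetyl and the C3 hydroxyl; rejoin C3 to C18 as a cyclopropyl ketone; cut C3–C4 and C3–C18 together (C3 carbenoid plus isopropenyl); then cut C13=C14 (olefination), C9–C11 (1,2-addition), C10–C1 and C10–C20 (enolate alkylations), back to (S)-carvone.
- Enabling feature: in ring A (C1–C5, C10) the quaternary gem-dimethyl carbon C4 lies between C5 and the C3 carbinol next to the C2 ketone. C4, C19 and a latent C18 are therefore the carvone isopropenyl group, and C3 is the carbene carbon of a C10–C1–C2(=O)–C3 diazoketone arm.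
- Forward: ring B is the carvone ring. C10 is made quaternary, the side chain is added at C9, and the enone is transposed and reduced to the C7=C8 alkene. The chain is extended to the E allylic silyl ether and the allyl group becomes the diazoketone. Ring A closes in step 13 as a bicyclo[4.1.0]heptan-2-one, whose C3–C18 bond is then cleaved reductively to give the C4 gem-dimethyl group and the C2–C3 enolate for hydroxylation.
- Stereochemistry: C5 from (S)-carvone; C10 by allylation anti to the isopropenyl group; C9 by axial protonation in the dissolving-metal reduction; C13=C14 (E) by Horner–Wadsworth–Emmons olefination; C3 by base equilibration of the ketol to the equatorial alcohol.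

Key step: step 13

Remark: labdane numbering is used for every intermediate (carvone C1, C2, C3, C4, C5, C6 = C9, C8, C7, C6, C5, C10; C18 and C19 are the C4 methyls, C20 the C10 methyl); the amide bases and Bu4NF are taken as commercial solutions.

**Route**

Step 1
Reactants: 1 (S)-(+)-carvone
Product: 3 trans-6-methylcarvone (new C10 methyl trans to the C5 isopropenyl group; the minor cis epimer is carried along), via carvone lithium enolate 2 (not isolated)
Conditions: LiN(iPr)2, THF, −78 °C; MeI, −78 → 0 °C
Reagents that add atoms: iodomethane, CI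
Why: Kinetic deprotonation at the α′ methylene (C10) gives the cross-conjugated enolate, whose C-methylation is a standard enolate alkylation, and the new centre is flattened again in step 2 so its configuration is immaterial.

Step 2
Reactants: 3 trans-6-methylcarvone; 4 allyl bromide
Product: 6 6-allyl-6-methylcarvone (allyl trans and methyl cis to the isopropenyl group), via methylcarvone lithium enolate 5 (not isolated)
Conditions: LiN(iPr)2, THF, −78 → 0 °C; 4, DMPU, −78 → 25 °C
Reagents that add atoms: none
Why: Enolate alkylation creates the quaternary C10, the allyl group entering on the face opposite the neighbouring C5 isopropenyl group (1,2-induction), which places the future C1 trans and C20 cis to the isopropenyl group as the target requires.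

Step 3
Reactants: 6 6-allyl-6-methylcarvone; 7 2-(2-bromoethyl)-2-methyl-1,3-dioxolane
Product: 9 C9 tertiary allylic alcohol carrying the 2-(2-methyl-1,3-dioxolan-2-yl)ethyl chain (C9 epimers), via Grignard reagent 8 (not isolated)
Conditions: 7, Mg, THF, 25 °C; then 6, CeCl3, THF, −78 → 0 °C; aq NH4Cl
Reagents that add atoms: none
Why: Cerium trichloride-promoted Grignard addition (organocerium-type 1,2-addition) puts C11–C13 and C16 on the hindered C9 carbonyl and not on C7, and the configuration of the new carbinol carbon is irrelevant because it becomes trigonal in step 4.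

Step 4
Reactants: 9 C9 tertiary allylic alcohol
Product: 10 transposed enone (C7 ketone; C8=C9 bearing the C17 methyl and the side chain)
Conditions: pyridinium chlorochromate [C5H5NH][CrO3Cl], 4 Å MS, CH2Cl2, 25 °C
Reagents that add atoms: pyridinium chlorochromate, [O-][Cr](=O)(=O)Cl.c1cc[nH+]cc1 (an oxo oxygen becomes the C7 carbonyl oxygen)
Why: Babler–Dauben oxidative transposition, in which the tertiary allylic chromate ester undergoes a [3,3] shift to C7 and is then oxidised to the enone, is standard for 1-alkylcyclohex-2-enols and leaves the ketal and the isolated alkenes alone.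

Step 5
Reactants: 10 transposed enone
Product: 12 C7 enol triflate (C7=C8; C9–H on the face of C5–H), via C7 lithium enolate 11 (not isolated)
Conditions: Li, NH3(l)/THF, t-BuOH (1 equiv), −78 °C; isoprene; NH3 off; PhNTf2, THF, −78 → 25 °C; aq NH4Cl
Reagents that add atoms: N-phenylbis(trifluoromethanesulfonimide), O=S(=O)(N(c1ccccc1)S(=O)(=O)C(F)(F)F)C(F)(F)F
Why: Dissolving-metal (Birch-type) enone reduction protonates the C9 carbanion axially in the half-chair that keeps the C10 allyl and C5 isopropenyl groups equatorial, that is on the face opposite the axial C10 methyl, which sets C9–H cis to C5–H, and the regiodefined C7 enolate is trapped on oxygen as the triflate.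

Step 6
Reactants: 12 C7 enol triflate
Product: 13 ring B diene ketal (C7=C8 alkene; allyl and isopropenyl and dioxolane intact)
Conditions: Pd(OAc)2 (cat.), PPh3, Bu3N, HCO2H, DMF, 60 °C
Reagents that add atoms: none
Why: Palladium-catalysed formate reduction of an enol triflate (oxidative addition, formate-to-hydride exchange, reductive elimination) replaces the triflate by hydrogen without moving the C7=C8 double bond or touching C9.

Step 7
Reactants: 13 ring B diene ketal
Product: 14 C13 methyl ketone
Conditions: 1 M HCl, THF, 25 °C
Reagents that add atoms: water, O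
Why: Acid-catalysed ketal hydrolysis unmasks the methyl ketone under conditions too mild to hydrate or isomerise the alkenes.

Step 8
Reactants: 14 C13 methyl ketone; 15 triethyl phosphonoacetate
Product: 17 (E)-ethyl enoate (C13=C14; ester carbon C15), via sodium phosphonate carbanion 16 (not isolated)
Conditions: 15, NaH, THF, 0 °C; then 14, 0 → 50 °C
Reagents that add atoms: none
Why: Horner–Wadsworth–Emmons olefination of the methyl ketone should favour the E-trisubstituted enoate (ester trans to the larger C12 chain), and the minor Z isomer is to be removed by chromatography here or at the alcohol stage.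

Step 9
Reactants: 17 (E)-ethyl enoate
Product: 18 (E)-allylic alcohol (C15–OH)
Conditions: iBu2AlH, CH2Cl2, −78 °C; aq potassium sodium tartrate
Reagents that add atoms: none
Why: 1,2-Reduction of the α,β-unsaturated ester by the aluminium hydride at low temperature gives the allylic alcohol without touching the isolated alkenes or the E geometry.

Step 10
Reactants: 18 (E)-allylic alcohol
Product: 19 C15 tert-butyldimethylsilyl ether
Conditions: TBSCl, imidazole, CH2Cl2, 25 °C
Reagents that add atoms: tert-butyldimethylsilyl chloride, CC(C)(C)[Si](C)(C)Cl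
Why: Standard silylation of the primary allylic alcohol shields the hydroxyl from the amide base of step 12 and from O–H insertion by the carbenoid in step 13.

Step 11
Reactants: 19 C15 tert-butyldimethylsilyl ether
Product: 20 C2 methyl ketone (C10–CH2–CO–CH3)
Conditions: PdCl2 (cat.), CuCl, O2 (1 atm), DMF/H2O, 25 °C
Reagents that add atoms: water, O
Why: Tsuji–Wacker oxidation (Markovnikov hydroxypalladation, β-hydride elimination) is selective for the monosubstituted terminal alkene over the 1,1-disubstituted isopropenyl and the two trisubstituted alkenes, so only the allyl group becomes the methyl ketone.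

Step 12
Reactants: 20 C2 methyl ketone
Product: 23 diazoketone (C10–C1H2–C2(=O)–C3H=N2; C5 isopropenyl), via lithium enolate 21 (not isolated), via trifluoroacetyl ketone 22 (not isolated)
Conditions: LiN(SiMe3)2, THF, −78 °C; CF3CO2CH2CF3; 5% HCl wash; then MsN3, Et3N, H2O, MeCN, 25 °C
Reagents that add atoms: methanesulfonyl azide, CS(=O)(=O)N=[N+]=[N-]; 2,2,2-trifluoroethyl trifluoroacetate, O=C(OCC(F)(F)F)C(F)(F)F (supplies the trifluoroacetyl group of 22 only)
Why: Detrifluoroacetylative (Regitz-type deacylative) diazo transfer works because the kinetic enolate forms at the methyl group and not at the neopentyl C1 methylene, is acylated by the trifluoroacetate, and the activated 1,3-diketone takes the diazo group at C3 from the sulfonyl azide with loss of the trifluoroacetyl group as its sulfonamide.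

Step 13
Reactants: 23 diazoketone
Product: 24 tricyclic cyclopropyl ketone (C3–C4–C18 cyclopropane fused to ring A; C18 on the face of C5–H)
Conditions: dirhodium tetrakis(caprolactamate) Rh2(C6H10NO)4 (1 mol%), CH2Cl2, 40 °C, 23 added by syringe pump over 10 h (final 0.005 M)
Reagents that add atoms: none
Why: The catalyst extrudes dinitrogen from 23 to give an electrophilic rhodium carbenoid at C3, which adds in a concerted, asynchronous [2+1] manner across the C4=C18 bond of the isopropenyl group and so forms C3–C4 and C3–C18 at once. The closest known reaction type is the rhodium- or copper-catalysed intramolecular cyclopropanation of a 1-diazohept-6-en-2-one to a bicyclo[4.1.0]heptan-2-one. Ring A closes by 6-exo attack of C3 on the internal alkene carbon C4 through a chair-like array, the trans ring fusion being preset by the trans-diequatorial C10 arm and C5 isopropenyl group, and the three-membered ring closes in the same event by bonding of C3 to the terminal carbon C18. The new stereocentres C3 and C4 are necessarily cis on the cyclopropane (syn addition) and should form with C18 on the face of C5–H, away from the axial C10 methyl, but both are erased in step 15 so either face would serve. The step needs chemoselectivity for the isopropenyl group over the C7=C8 and C13=C14 alkenes and over insertion into the allylic C5–H and C9–H bonds. This is secured by reach (only C4=C18 can be met in a strain-free six-ring array), by the higher nucleophilicity of the 1,1-disubstituted alkene, by the carboxamidate ligands, which make the carbenoid less electrophilic and so disfavour C–H insertion, and by slow addition at high dilution, which suppresses carbene dimerisation and intermolecular reaction.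

Step 14
Reactants: 24 tricyclic cyclopropyl ketone
Product: 25 hydroxy cyclopropyl ketone (free C15–OH)
Conditions: Bu4NF, THF, 0 → 25 °C; aq NH4Cl
Reagents that add atoms: none
Why: Fluoride-mediated desilylation frees the C15 hydroxyl, which in step 15 serves as the internal proton donor and, as its alkoxide, resists reductive allylic C–O cleavage, while the cyclopropyl ketone is untouched.

Step 15
Reactants: 25 hydroxy cyclopropyl ketone
Product: 27 3-epi ketol (4,4-dimethyl; C2 ketone; axial C3–OH on the face of C5–H; free C15–OH), via dilithium enolate alkoxide 26 (not isolated)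
Conditions: Li, NH3(l)/THF, −78 °C; isoprene; NH3 off; THF, (1S)-(+)-(10-camphorsulfonyl)oxaziridine, −78 → 0 °C; aq NH4Cl
Reagents that add atoms: (1S)-(+)-(10-camphorsulfonyl)oxaziridine, CC1(C)[C@@H]2CC[C@]13CS(=O)(=O)N4O[C@@]34C2
Why: Dissolving-metal reductive cleavage of the cyclopropyl ketone breaks C3–C18, the cyclopropane bond that overlaps with the carbonyl π system of a bicyclo[4.1.0]heptan-2-one, so C18 becomes the second C4 methyl and the enolate exists only toward C3, and this enolate is hydroxylated by the N-sulfonyloxaziridine (Davis-type enolate oxidation), oxygen being expected to enter anti to the pseudoaxial C4 methyl and the C10 methyl to give the axial alcohol, whose configuration is corrected in step 16.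

Step 16
Reactants: 27 3-epi ketol
Product: 28 ketol diol (equatorial C3–OH on the face of the C10 methyl; C2 ketone; free C15–OH)
Conditions: K2CO3, degassed MeOH, argon, 40 °C
Reagents that add atoms: none
Why: Base-mediated α-ketol epimerisation through the C2–C3 enediolate should converge on the equatorial C3 alcohol, the thermodynamic ketol because the hydroxyl is equatorial and hydrogen-bonded in the carbonyl plane while the trigonal C2 avoids the axial hydrogen between the syn-axial C4 and C10 methyls that the transposed 3-oxo ketol would carry, so C3 is set under thermodynamic control.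

Step 17
Reactants: 28 ketol diol
Product: 29 CNP0164008.1 (C15 acetate)
Conditions: Ac2O (1.1 equiv), pyridine, CH2Cl2, 0 °C
Reagents that add atoms: acetic anhydride, CC(=O)OC(C)=O
Why: Acylation distinguishes the unhindered primary allylic alcohol from the secondary C3 alcohol, which is neopentyl-like and hydrogen-bonded to the C2 ketone, so one equivalent of anhydride without an acyl-transfer catalyst should acetylate only C15.

**Compound list**

1 | (S)-(+)-carvone | CC1=CC[C@@H](CC1=O)C(C)=C | starting material
2 | carvone lithium enolate (C9–OLi, C9=C10) | [Li]OC1=C[C@@H](C(C)=C)CC=C1C | intermediate (not isolated)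
3 | trans-6-methylcarvone, (5S,6R)-2,6-dimethyl-5-(prop-1-en-2-yl)cyclohex-2-en-1-one | O=C1C(C)=CC[C@H](C(C)=C)[C@H]1C | intermediate
4 | allyl bromide | C=CCBr | starting material
5 | methylcarvone lithium enolate (C9–OLi, C9=C10) | [Li]OC1=C(C)[C@@H](C(C)=C)CC=C1C | intermediate (not isolated)
6 | 6-allyl-6-methylcarvone, (5R,6R)-2,6-dimethyl-6-(prop-2-en-1-yl)-5-(prop-1-en-2-yl)cyclohex-2-en-1-one (allyl trans to isopropenyl) | O=C1C(C)=CC[C@H](C(C)=C)[C@@]1(C)CC=C | intermediate
7 | 2-(2-bromoethyl)-2-methyl-1,3-dioxolane | CC1(CCBr)OCCO1 | starting material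
8 | [2-(2-methyl-1,3-dioxolan-2-yl)ethyl]magnesium bromide | CC1(CC[Mg]Br)OCCO1 | intermediate (not isolated)
9 | C9 tertiary allylic alcohol (C7=C8; C9 bears OH and the dioxolanylethyl chain; both C9 epimers, centre left open) | CC1(CCC2(O)C(C)=CC[C@H](C(C)=C)[C@@]2(C)CC=C)OCCO1 | intermediate
10 | transposed enone (C7 ketone, C8=C9) | CC1(CCC2=C(C)C(=O)C[C@H](C(C)=C)[C@@]2(C)CC=C)OCCO1 | intermediate
11 | C7 lithium enolate (C7=C8; C9–H cis to C5–H) | CC1(CC[C@@H]2C(C)=C(O[Li])C[C@H](C(C)=C)[C@@]2(C)CC=C)OCCO1 | intermediate (not isolated)
12 | C7 enol triflate | CC1(CC[C@@H]2C(C)=C(OS(=O)(=O)C(F)(F)F)C[C@H](C(C)=C)[C@@]2(C)CC=C)OCCO1 | intermediate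
13 | ring B diene ketal (C7=C8 alkene, C10 allyl, C5 isopropenyl, C13 dioxolane) | CC1(CC[C@@H]2C(C)=CC[C@H](C(C)=C)[C@@]2(C)CC=C)OCCO1 | intermediate
14 | C13 methyl ketone | CC(=O)CC[C@@H]1C(C)=CC[C@H](C(C)=C)[C@@]1(C)CC=C | intermediate
15 | triethyl phosphonoacetate | CCOC(=O)CP(=O)(OCC)OCC | starting material
16 | sodium salt of triethyl phosphonoacetate | CCOC(=O)[CH-]P(=O)(OCC)OCC.[Na+] | intermediate (not isolated)
17 | (E)-ethyl enoate (C13=C14, ester at C15) | CCOC(=O)/C=C(\C)CC[C@@H]1C(C)=CC[C@H](C(C)=C)[C@@]1(C)CC=C | intermediate
18 | (E)-allylic alcohol (C15–OH) | OC/C=C(\C)CC[C@@H]1C(C)=CC[C@H](C(C)=C)[C@@]1(C)CC=C | intermediate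
19 | C15 tert-butyldimethylsilyl ether | CC(C)(C)[Si](C)(C)OC/C=C(\C)CC[C@@H]1C(C)=CC[C@H](C(C)=C)[C@@]1(C)CC=C | intermediate
20 | C2 methyl ketone (C10–CH2–CO–CH3) | CC(C)(C)[Si](C)(C)OC/C=C(\C)CC[C@@H]1C(C)=CC[C@H](C(C)=C)[C@@]1(C)CC(C)=O | intermediate
21 | lithium enolate of 20 at the methyl group (C2=C3) | CC(C)(C)[Si](C)(C)OC/C=C(\C)CC[C@@H]1C(C)=CC[C@H](C(C)=C)[C@@]1(C)CC(=C)O[Li] | intermediate (not isolated)
22 | trifluoroacetyl ketone (C3–COCF3) | CC(C)(C)[Si](C)(C)OC/C=C(\C)CC[C@@H]1C(C)=CC[C@H](C(C)=C)[C@@]1(C)CC(=O)CC(=O)C(F)(F)F | intermediate (not isolated)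
23 | diazoketone (C10–CH2–CO–CHN2; C5 isopropenyl; C15 silyl ether) | CC(C)(C)[Si](C)(C)OC/C=C(\C)CC[C@@H]1C(C)=CC[C@H](C(C)=C)[C@@]1(C)CC(=O)C=[N+]=[N-] | intermediate
24 | tricyclic cyclopropyl ketone (C3–C4–C18 cyclopropane on the face of C5–H) | CC(C)(C)[Si](C)(C)OC/C=C(\C)CC[C@@H]1C(C)=CC[C@@H]2[C@@]3(C)C[C@H]3C(=O)C[C@@]12C | intermediate
25 | hydroxy cyclopropyl ketone | OC/C=C(\C)CC[C@@H]1C(C)=CC[C@@H]2[C@@]3(C)C[C@H]3C(=O)C[C@@]12C | intermediate
26 | dilithium C2–C3 enolate C15 alkoxide (4,4-dimethyl) | [Li]OC/C=C(\C)CC[C@@H]1C(C)=CC[C@@H]2C(C)(C)C=C(O[Li])C[C@@]12C | intermediate (not isolated)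
27 | 3-epi ketol (axial C3–OH, cis to C5–H) | OC/C=C(\C)CC[C@@H]1C(C)=CC[C@@H]2C(C)(C)[C@@H](O)C(=O)C[C@@]12C | intermediate
28 | ketol diol (equatorial C3–OH, cis to the C10 methyl) | OC/C=C(\C)CC[C@@H]1C(C)=CC[C@@H]2C(C)(C)[C@H](O)C(=O)C[C@@]12C | intermediate
29 | CNP0164008.1 | CC(=O)OC/C=C(\C)CC[C@@H]1C(C)=CC[C@@H]2C(C)(C)[C@H](O)C(=O)C[C@@]12C | target

**Step count and risks**

Total step count: 17. Longest linear sequence: 17 steps, from 1 to 29.

Steps most likely to fail:

1. Step 5. The C9 carbanion may be protonated on the wrong face if the reduction runs through the half-chair with axial allyl and isopropenyl groups, and O-sulfonylation of the hindered tetrasubstituted enolate may be incomplete. The fallback sets out from 10 and comes back at 13, bypassing 12.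
   - Corey–Bakshi–Shibata reduction of 10, with (S)-1-methyl-3,3-diphenyl-tetrahydro-1H,3H-pyrrolo[1,2-c][1,3,2]oxazaborole and BH3·SMe2 in THF at −20 °C, should give the C7 allylic alcohol F1 with its hydroxyl on the face of the C10 methyl.
   - A reductive allylic transposition of the Myers type follows (2-nitrobenzenesulfonylhydrazide, PPh3, diethyl azodicarboxylate, THF, −30 → 25 °C). Mitsunobu displacement with inversion gives the N-allylic sulfonylhydrazine F2, loss of sulfinic acid gives the allylic diazene F3, and F3 loses dinitrogen while delivering hydrogen suprafacially to C9 on the face of C5–H.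
   - The double bond moves to C7=C8 and the product is 13, its C9 configuration now fixed by the reagent-controlled C7 carbinol.

2. Step 15. Proton transfer to the hindered C3 enolate, or slow oxygen transfer after removal of ammonia, would leave the plain 4,4-dimethyl ketone and lose the regiochemical information; lithium amide from the quench may also consume oxidant. The fallback sets out from 25 and comes back at 27.
   - 25 is reduced with Li/NH3 as before, but the enolate 26 is silylated (Me3SiCl, Et3N, THF, −78 → 0 °C) and isolated as the bis(trimethylsilyl) enol ether F4.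
   - Rubottom oxidation with dimethyldioxirane (1 equiv, acetone/CH2Cl2, −78 °C), in which the far more nucleophilic silyl enol ether should react before the trisubstituted alkenes, gives the silyloxy epoxide F5.
   - Citric acid in methanol opens the epoxide and removes both silyl groups to give 27.

3. Step 13. The carbenoid may insert into the allylic C5–H or C9–H bond (five-ring closure) or dimerise in competition with cyclopropanation. The fallback sets out from 20 and comes back at 24 without a carbenoid.
   - The kinetic enolate 21 is aminomethylated with dimethylmethyleneammonium iodide to the Mannich base F6.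
   - Quaternisation with MeI and elimination with NaHCO3 give the vinyl ketone F7.
   - Ring-closing metathesis of the vinyl ketone with the isopropenyl group (second-generation Grubbs catalyst, RuCl2(=CHPh)(PCy3)(H2IMes), toluene, 80 °C) expels ethylene and closes ring A as the ring A enone F8.
   - Corey–Chaykovsky cyclopropanation (Me3S(O)I, NaH, DMSO, 25 → 50 °C) adds a new C18 methylene across C3=C4 from the face away from the C10 methyl and gives 24.

**Further compounds**

F1 | step 5 | C7 allylic alcohol (C8=C9; C7–OH on the face of the C10 methyl) | CC1(CCC2=C(C)[C@H](O)C[C@H](C(C)=C)[C@@]2(C)CC=C)OCCO1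
F2 | step 5 | C7 N-(2-nitrobenzenesulfonyl)hydrazine (C7 inverted) | CC1(CCC2=C(C)[C@@H](N(N)S(=O)(=O)c3ccccc3[N+](=O)[O-])C[C@H](C(C)=C)[C@@]2(C)CC=C)OCCO1
F3 | step 5 | C7 allylic diazene | CC1(CCC2=C(C)[C@@H](N=N)C[C@H](C(C)=C)[C@@]2(C)CC=C)OCCO1
F4 | step 15 | bis(trimethylsilyl) derivative (C2–C3 silyl enol ether, C15 silyl ether) | C[Si](C)(C)OC/C=C(\C)CC[C@@H]1C(C)=CC[C@@H]2C(C)(C)C=C(O[Si](C)(C)C)C[C@@]12C
F5 | step 15 | 2-trimethylsilyloxy 2,3-epoxide (epoxide oxygen on the face of C5–H) | C[Si](C)(C)OC/C=C(\C)CC[C@@H]1C(C)=CC[C@@H]2C(C)(C)[C@H]3O[C@@]3(O[Si](C)(C)C)C[C@@]12C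
F6 | step 13 | Mannich base (C3–CH2NMe2) | CC(C)(C)[Si](C)(C)OC/C=C(\C)CC[C@@H]1C(C)=CC[C@H](C(C)=C)[C@@]1(C)CC(=O)CCN(C)C
F7 | step 13 | vinyl ketone (C10–CH2–CO–CH=CH2) | CC(C)(C)[Si](C)(C)OC/C=C(\C)CC[C@@H]1C(C)=CC[C@H](C(C)=C)[C@@]1(C)CC(=O)C=C
F8 | step 13 | ring A enone (C2 ketone, C3=C4, C4 methyl) | CC(C)(C)[Si](C)(C)OC/C=C(\C)CC[C@@H]1C(C)=CC[C@@H]2C(C)=CC(=O)C[C@@]12C
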